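**Assumption:** the target is (+)-lariciresinol 9-O-stearate, (2S,3R,4R) on the oxolane ring as drawn; dihydroferulic acid, (S)-4-benzyloxazolidin-2-one and vinyl stearate are taken as cheap catalogue chemicals.

**Retrosynthetic overview**
1. Target 11 ⇒ ester C–O bond: (+)-lariciresinol 9 plus a stearoyl donor, acylating only the primary hydroxyl.
2. 9 ⇒ benzylic C2–O bond of the oxolane (the only ring, closed in step 4): C2-symmetric (−)-secoisolariciresinol 7 via a p-quinone methide; either arm gives the same product and the closure sets C2.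
3. 7 ⇒ reduction of bis-imide 6; the central C–C bond comes from auxiliary-controlled oxidative homocoupling of imide 4, which sets the future C3 and C4.
4. 4 ⇒ dihydroferulic acid 1 and (S)-4-benzyloxazolidin-2-one 2; pivaloyl chloride both caps the phenol and activates the acid.

**Step 1**
Reactants: 1 3-(4-hydroxy-3-methoxyphenyl)propanoic acid (dihydroferulic acid); 2 (S)-4-benzyloxazolidin-2-one
Product: 4 (S)-4-benzyl-3-{3-[3-methoxy-4-(pivaloyloxy)phenyl]propanoyl}oxazolidin-2-one, via mixed pivalic anhydride 3 (not isolated)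
Conditions: pivaloyl chloride (2.2 equiv), Et3N (3.5 equiv), THF, −10 → 20 °C; then LiCl (1.2 equiv), 2 (0.95 equiv), 20 °C
Reagents that add atoms: pivaloyl chloride, CC(C)(C)C(Cl)=O
Why: Excess pivaloyl chloride turns the carboxylate into the mixed pivalic anhydride and caps the phenol as its pivalate, and the LiCl-activated oxazolidinone then attacks the unhindered anhydride carbonyl (mixed-anhydride N-acylation of an Evans auxiliary); no new stereocentre.

**Step 2**
Reactants: 4 (S)-4-benzyl-3-{3-[3-methoxy-4-(pivaloyloxy)phenyl]propanoyl}oxazolidin-2-one (2 equivalents)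
Product: 6 (4S,4'S)-3,3'-[(2R,3R)-2,3-bis(3-methoxy-4-pivaloyloxybenzyl)butanedioyl]bis(4-benzyloxazolidin-2-one), via lithium Z-enolate 5 (not isolated)
Conditions: LiN(iPr)2 (1.05 equiv), THF, −78 °C; then TiCl4 (1.05 equiv), −78 → 0 °C
Reagents that add atoms: none
Why: Transmetalation of the chelated Z-enolate to a tetravalent titanium enolate triggers electron transfer to trivalent titanium and C–C coupling on the enolate face away from the auxiliary benzyl group, so both new centres form R as in an Evans alkylation (oxidative enolate homocoupling, precedented for 3-arylpropanoyl oxazolidinones; the aryl pivalates have no α-hydrogen and tolerate the base at −78 °C; minor diastereomers are removed by crystallisation).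

**Step 3**
Reactants: 6 (4S,4'S)-3,3'-[(2R,3R)-2,3-bis(3-methoxy-4-pivaloyloxybenzyl)butanedioyl]bis(4-benzyloxazolidin-2-one)
Product: 7 (2R,3R)-2,3-bis(4-hydroxy-3-methoxybenzyl)butane-1,4-diol ((−)-secoisolariciresinol)
Conditions: LiAlH4 (excess), THF, 0 → 20 °C; then aq. KNaC4H4O6, pH 4
Reagents that add atoms: none
Why: LiAlH4 cleaves both exocyclic imide carbonyls to primary alcohols and both aryl pivalates to phenols in one operation without touching the two stereocentres (hydride reduction; the auxiliary is recovered).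

**Step 4**
Reactants: 7 (2R,3R)-2,3-bis(4-hydroxy-3-methoxybenzyl)butane-1,4-diol
Product: 9 4-[(2S,3R,4R)-4-(4-hydroxy-3-methoxybenzyl)-3-(hydroxymethyl)oxolan-2-yl]-2-methoxyphenol ((+)-lariciresinol), via p-quinone methide 8 (not isolated)
Conditions: DDQ (0.6 equiv, added over 1 h), NaHCO3, 1,4-dioxane, 15 °C
Reagents that add atoms: none
Why: Proposed new method: oxidant-limited dehydrogenative cycloetherification, in which DDQ removes a hydride equivalent (phenol O–H, then benzylic C–H) from one guaiacyl arm to give p-quinone methide 8, whose exocyclic carbon is captured in a 5-exo oxa-1,6-addition by the hydroxymethyl group of the other arm; because 7 is C2-symmetric both arms give the same oxolane, and the aryl group settles trans to the neighbouring CH2OH (envelope transition state with both pseudo-equatorial, and reversible ring opening under the weakly acidic hydroquinone by-product), which sets C2 as S; 0.6 equiv of oxidant and NaHCO3 buffering hold back the second cyclisation to pinoresinol, over-oxidation at the new benzylic ether C–H and the acid-driven Friedel–Crafts closure to the aryltetralin, and unreacted 7 is recycled (expected about 40% per pass); closest known reaction type: quinone dehydrogenation of 4-alkylphenols to p-quinone methides with intermolecular alcohol addition, and the acid-catalysed cyclisation of 7-hydroxysecoisolariciresinol to lariciresinol.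

**Step 5**
Reactants: 9 4-[(2S,3R,4R)-4-(4-hydroxy-3-methoxybenzyl)-3-(hydroxymethyl)oxolan-2-yl]-2-methoxyphenol; 10 vinyl stearate (ethenyl octadecanoate)
Product: 11 [(2S,3R,4R)-2-(4-hydroxy-3-methoxyphenyl)-4-(4-hydroxy-3-methoxybenzyl)oxolan-3-yl]methyl octadecanoate (CNP0168412.1)
Conditions: Novozym 435 (immobilised Candida antarctica lipase B), 10 (2 equiv), 2-methylbutan-2-ol, 50 °C
Reagents that add atoms: none
Why: The lipase forms a stearoyl-enzyme from the vinyl ester and transfers it only to the primary aliphatic hydroxyl, since phenols are not acylated by this serine hydrolase, and tautomerisation of vinyl alcohol to acetaldehyde makes the transesterification irreversible (lipase-catalysed regioselective acylation; no stereocentre is touched).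

**Compound list**
1 | 3-(4-hydroxy-3-methoxyphenyl)propanoic acid (dihydroferulic acid) | COc1cc(CCC(=O)O)ccc1O | starting material
2 | (S)-4-benzyloxazolidin-2-one | O=C1N[C@@H](Cc2ccccc2)CO1 | starting material
3 | 3-[3-methoxy-4-(pivaloyloxy)phenyl]propanoic pivalic anhydride | COc1cc(CCC(=O)OC(=O)C(C)(C)C)ccc1OC(=O)C(C)(C)C | intermediate
4 | (S)-4-benzyl-3-{3-[3-methoxy-4-(pivaloyloxy)phenyl]propanoyl}oxazolidin-2-one | COc1cc(CCC(=O)N2[C@@H](Cc3ccccc3)COC2=O)ccc1OC(=O)C(C)(C)C | intermediate
5 | lithium (Z)-enolate of 4 | COc1cc(C/C=C(\O[Li])N2[C@@H](Cc3ccccc3)COC2=O)ccc1OC(=O)C(C)(C)C | intermediate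
6 | (4S,4'S)-3,3'-[(2R,3R)-2,3-bis(3-methoxy-4-pivaloyloxybenzyl)butanedioyl]bis(4-benzyloxazolidin-2-one) | O=C1OC[C@H](Cc2ccccc2)N1C(=O)[C@H](Cc1ccc(OC(=O)C(C)(C)C)c(OC)c1)[C@@H](Cc1ccc(OC(=O)C(C)(C)C)c(OC)c1)C(=O)N1[C@@H](Cc2ccccc2)COC1=O | intermediate
7 | (2R,3R)-2,3-bis(4-hydroxy-3-methoxybenzyl)butane-1,4-diol ((−)-secoisolariciresinol) | OC[C@H](Cc1ccc(O)c(OC)c1)[C@@H](Cc1ccc(O)c(OC)c1)CO | intermediate
8 | 4-[(2R,3R)-4-hydroxy-3-(4-hydroxy-3-methoxybenzyl)-2-(hydroxymethyl)butylidene]-2-methoxycyclohexa-2,5-dien-1-one | OC[C@H](C=C1C=CC(=O)C(OC)=C1)[C@@H](Cc1ccc(O)c(OC)c1)CO | intermediate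
9 | 4-[(2S,3R,4R)-4-(4-hydroxy-3-methoxybenzyl)-3-(hydroxymethyl)oxolan-2-yl]-2-methoxyphenol ((+)-lariciresinol) | OC[C@H]1[C@@H](Cc2ccc(O)c(OC)c2)CO[C@@H]1c1ccc(O)c(OC)c1 | intermediate
10 | vinyl stearate (ethenyl octadecanoate) | CCCCCCCCCCCCCCCCCC(=O)OC=C | starting material
11 | [(2S,3R,4R)-2-(4-hydroxy-3-methoxyphenyl)-4-(4-hydroxy-3-methoxybenzyl)oxolan-3-yl]methyl octadecanoate | CCCCCCCCCCCCCCCCCC(=O)OC[C@H]1[C@@H](Cc2ccc(O)c(OC)c2)CO[C@@H]1c1ccc(O)c(OC)c1 | target

**Totals**
Total step count: 5. Longest linear sequence: 5 steps (1 → 4 → 6 → 7 → 9 → 11).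

**Three steps most likely to fail**

Step 2 (oxidative homocoupling). Yield and diastereomer ratio of such couplings are capricious, and the sense of induction must be confirmed on the first batch. The fallback builds the central bond stepwise by known chemistry, sets out from 4 and comes back at 7. The sodium enolate of 4 (NaN(SiMe3)2, THF, −78 °C) is alkylated with tert-butyl bromoacetate (Evans alkylation) to tert-butyl (3R)-4-[(4S)-4-benzyl-2-oxooxazolidin-3-yl]-3-[3-methoxy-4-(pivaloyloxy)benzyl]-4-oxobutanoate F1. NaBH4 in THF–water removes the auxiliary to give tert-butyl (3R)-4-hydroxy-3-[3-methoxy-4-(pivaloyloxy)benzyl]butanoate F2, which TFA in CH2Cl2 closes to (4R)-4-[3-methoxy-4-(pivaloyloxy)benzyl]oxolan-2-one F3. Commercial 4-(benzyloxy)-3-methoxybenzyl alcohol and PBr3 give 4-(benzyloxy)-3-methoxybenzyl bromide F4, which alkylates the lithium enolate of F3 (LiN(SiMe3)2, THF, −78 °C) anti to the existing benzyl group to give (3R,4R)-3-[4-(benzyloxy)-3-methoxybenzyl]-4-[3-methoxy-4-(pivaloyloxy)benzyl]oxolan-2-one F5. LiAlH4 reduces the lactone and the pivalate to (2R,3R)-2-[4-(benzyloxy)-3-methoxybenzyl]-3-(4-hydroxy-3-methoxybenzyl)butane-1,4-diol F6, and H2 over Pd/C in ethyl acetate removes the benzyl ether to give 7.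

Step 4 (the proposed new cycloetherification). It may give mixtures of 9, pinoresinol, the aryltetralin and over-oxidised material. The fallback is the known lactone-aldol route, sets out from 4 and comes back at 9. As described above, 4 is taken through tert-butyl (3R)-4-[(4S)-4-benzyl-2-oxooxazolidin-3-yl]-3-[3-methoxy-4-(pivaloyloxy)benzyl]-4-oxobutanoate F1 and tert-butyl (3R)-4-hydroxy-3-[3-methoxy-4-(pivaloyloxy)benzyl]butanoate F2 to (4R)-4-[3-methoxy-4-(pivaloyloxy)benzyl]oxolan-2-one F3. The lithium enolate of F3 (LiN(SiMe3)2, THF, −78 °C) adds to commercial vanillin acetate anti to the benzyl group to give (3S,4R)-3-[(4-acetoxy-3-methoxyphenyl)(hydroxy)methyl]-4-[3-methoxy-4-(pivaloyloxy)benzyl]oxolan-2-one F7 as a mixture of carbinol epimers, both usable. LiAlH4 reduces the lactone and both aryl esters to (1RS,2R,3R)-1-(4-hydroxy-3-methoxyphenyl)-3-(4-hydroxy-3-methoxybenzyl)-2-(hydroxymethyl)butane-1,4-diol F8. Dilute HCl in THF–water at 20 °C ionises the p-hydroxybenzylic alcohol and closes the oxolane stereoconvergently to the 2,3-trans product 9, the reaction being stopped before the aryltetralin forms.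

Step 5 (lipase acylation). The neopentyl-like primary alcohol on a crowded ring may be a slow substrate for the enzyme. The fallback activates the alcohol instead of the acyl donor, sets out from 9 and comes back at 11: Mitsunobu esterification with stearic acid, PPh3 and diisopropyl azodicarboxylate in THF at 0 → 20 °C. The carboxylic acid (pKa about 5) outcompetes the phenols (pKa about 10) as pronucleophile, so no phenol protection is needed and no new compound is made.

**Further compounds**
F1 | step 2 | tert-butyl (3R)-4-[(4S)-4-benzyl-2-oxooxazolidin-3-yl]-3-[3-methoxy-4-(pivaloyloxy)benzyl]-4-oxobutanoate | CC(C)(C)OC(=O)C[C@@H](Cc1ccc(OC(=O)C(C)(C)C)c(OC)c1)C(=O)N1[C@@H](Cc2ccccc2)COC1=O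
F2 | step 2 | tert-butyl (3R)-4-hydroxy-3-[3-methoxy-4-(pivaloyloxy)benzyl]butanoate | CC(C)(C)OC(=O)C[C@@H](Cc1ccc(OC(=O)C(C)(C)C)c(OC)c1)CO
F3 | step 2 | (4R)-4-[3-methoxy-4-(pivaloyloxy)benzyl]oxolan-2-one | O=C1C[C@@H](Cc2ccc(OC(=O)C(C)(C)C)c(OC)c2)CO1
F4 | step 2 | 4-(benzyloxy)-3-methoxybenzyl bromide | COc1cc(CBr)ccc1OCc1ccccc1
F5 | step 2 | (3R,4R)-3-[4-(benzyloxy)-3-methoxybenzyl]-4-[3-methoxy-4-(pivaloyloxy)benzyl]oxolan-2-one | O=C1[C@H](Cc2ccc(OCc3ccccc3)c(OC)c2)[C@@H](Cc2ccc(OC(=O)C(C)(C)C)c(OC)c2)CO1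
F6 | step 2 | (2R,3R)-2-[4-(benzyloxy)-3-methoxybenzyl]-3-(4-hydroxy-3-methoxybenzyl)butane-1,4-diol | OC[C@H](Cc1ccc(OCc2ccccc2)c(OC)c1)[C@@H](Cc1ccc(O)c(OC)c1)CO
F7 | step 4 | (3S,4R)-3-[(4-acetoxy-3-methoxyphenyl)(hydroxy)methyl]-4-[3-methoxy-4-(pivaloyloxy)benzyl]oxolan-2-one (carbinol epimers) | O=C1[C@H](C(O)c2ccc(OC(C)=O)c(OC)c2)[C@@H](Cc2ccc(OC(=O)C(C)(C)C)c(OC)c2)CO1
F8 | step 4 | (1RS,2R,3R)-1-(4-hydroxy-3-methoxyphenyl)-3-(4-hydroxy-3-methoxybenzyl)-2-(hydroxymethyl)butane-1,4-diol | OC[C@H](C(O)c1ccc(O)c(OC)c1)[C@@H](Cc1ccc(O)c(OC)c1)CO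
F0 | step 5 | none | none
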